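## Retrosynthetic overview
1. Ring C of the (2S)-flavanone unit is closed last. Chalcone isomerase cyclises the fully unprotected biflavonoid chalcone by 6-endo oxa-Michael addition, and this is the only stereo-defining event.
2. That chalcone comes from retro-oxa-Michael opening of the racemic biflavonoid. Its 3'–8'' biaryl bond is made by direct dehydrogenative C–H/C–H phenol coupling of (±)-naringenin with acacetin, with no halide, boron or protecting group.
3. Acacetin is made in one flask from phloroacetophenone and p-anisaldehyde by the chalcone → flavanone → flavone cascade.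
4. Order of events: flavone ring C (step 1), then the biaryl bond (step 2), then flavanone ring C opened and re-formed enantioselectively (step 3).

Assumption: chalcone isomerase (Medicago sativa sequence, His-tagged, over-expressed in E. coli from a purchased synthetic gene) counts as an accessible catalyst. The 3'–8'' axis is taken as configurationally labile at room temperature, so C2 is the only stereo-element to control.

## Route

Step 1
Reactants: 1 2',4',6'-trihydroxyacetophenone (phloroacetophenone); 2 4-methoxybenzaldehyde (p-anisaldehyde)
Product: 5 acacetin, via methoxychalcone 3 (not isolated), via isosakuranetin 4 (not isolated)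
Conditions: pyrrolidine (0.5 equiv), DMSO, 80 °C, 4 h; then I2 (10 mol %), 140 °C, 3 h, Ar sweep
Reagents that add atoms: none
Why: This is a domino Claisen–Schmidt condensation / oxa-Michael cyclisation / iodine–DMSO dehydrogenation in which pyrrolidine activates 2 as its iminium ion and condenses it with the methyl ketone of 1 to chalcone 3, an ortho-phenol closes ring C to racemic flavanone 4 (its stereocentre is erased again at once), and catalytic I2 with DMSO as terminal oxidant iodinates C3 and eliminates HI to give the flavone; this is the order followed by chalcone isomerase and flavone synthase, the two ortho-hydroxyls of 1 are equivalent so only one flavone can form, and reversible Betti-type C-alkylation of ring A is drained by the irreversible aromatisation.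

Step 2
Reactants: 5 acacetin (3 equiv); 6 (±)-naringenin (1 equiv)
Product: 7 (±)-2,3-dihydropodocarpusflavone A
Conditions: undivided cell, boron-doped diamond anode, Pt cathode, 3 mA cm−2, 1.8 F mol−1 on 6, [Bu3NMe][O3SOMe] (0.1 M), HFIP–MeOH 85:15, 45 °C
Reagents that add atoms: none
Why: Proposed new method: the para-alkylphenol of ring B of 6 is the most easily oxidised site present (both acylphloroglucinol rings A and the anisyl ring lie roughly 0.2 V or more higher), its HFIP-stabilised phenoxyl radical is attacked at the free ortho carbon C3' by the most electron-rich carbon in the flask, C8 of 5 (the site of Mannich and azo coupling in 5,7-dihydroxyflavones, δC about 94 against 99 for C6), and a second electron transfer with rearomatisation gives the 3'–8'' biaryl as in the enzymatic phenol coupling of the biosynthesis; homo-coupling through ring A of 6 is held down by the threefold, recoverable excess of 5, over-oxidation is limited by stopping before 6 is used up, no stereocentre is set (C2 stays racemic), and the closest known reactions are the anodic dehydrogenative phenol–arene cross-coupling in HFIP and the photocatalytic ortho coupling of tyrosine-type phenols.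

Step 3
Reactants: 7 (±)-2,3-dihydropodocarpusflavone A
Product: 9 (2S)-2,3-dihydropodocarpusflavone A, via ring-opened chalcone 8 (not isolated)
Conditions: KOH (50% w/v aq), Ar, 0→23 °C, 45 min; pour into ice-cold 0.1 M KH2PO4 (final pH about 7, 1 mM in 8); at once recombinant chalcone isomerase (20 mg L−1), 10 °C, 30 min; capture on HP-20 resin, elute with MeOH
Reagents that add atoms: none
Why: Proposed new method: cold concentrated KOH opens ring C of the flavanone unit by E1cB retro-oxa-Michael reaction to the chalcone polyanion 8 (the classical way from naringenin to naringenin chalcone; the flavone unit, present as its electron-rich dianion, resists cold alkali), which erases C2, and after the fast quench to pH 7, where uncatalysed closure takes hours, chalcone isomerase holds the 2',4',6'-trihydroxyphenyl enone so that the 2'-phenolate adds to one enone face only (enzymatic intramolecular oxa-Michael addition, about 10^7-fold over background) and sets C2 as (S); the enzyme reads ring A and the enone, both native here, while the ring B end sits at the mouth of its cleft and already accepts 3-hydroxy- and 3-methoxychalcones, so the flavonyl group at C3 should point outward, the closest known reaction being the isomerase-catalysed cyclisation of naringenin chalcone to (2S)-naringenin.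

## Compound list
1 | 2',4',6'-trihydroxyacetophenone (phloroacetophenone) | CC(=O)c1c(O)cc(O)cc1O | starting material
2 | 4-methoxybenzaldehyde (p-anisaldehyde) | COc1ccc(C=O)cc1 | starting material
3 | (E)-2',4',6'-trihydroxy-4-methoxychalcone | COc1ccc(/C=C/C(=O)c2c(O)cc(O)cc2O)cc1 | intermediate
4 | (±)-isosakuranetin (5,7-dihydroxy-4'-methoxyflavanone, racemic at C2) | COc1ccc(C2CC(=O)c3c(O)cc(O)cc3O2)cc1 | intermediate
5 | acacetin (5,7-dihydroxy-4'-methoxyflavone) | COc1ccc(-c2cc(=O)c3c(O)cc(O)cc3o2)cc1 | intermediate
6 | (±)-naringenin (5,7,4'-trihydroxyflavanone, racemic at C2) | O=C1CC(c2ccc(O)cc2)Oc2cc(O)cc(O)c21 | starting material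
7 | (±)-2,3-dihydropodocarpusflavone A (naringenin C3' bonded to acacetin C8, racemic at C2) | COc1ccc(-c2cc(=O)c3c(O)cc(O)c(-c4cc(C5CC(=O)c6c(O)cc(O)cc6O5)ccc4O)c3o2)cc1 | intermediate
8 | 8-{2-hydroxy-5-[(E)-3-oxo-3-(2,4,6-trihydroxyphenyl)prop-1-enyl]phenyl}acacetin (biflavonoid chalcone, formed as its potassium polyanion) | COc1ccc(-c2cc(=O)c3c(O)cc(O)c(-c4cc(/C=C/C(=O)c5c(O)cc(O)cc5O)ccc4O)c3o2)cc1 | intermediate
9 | (2S)-2,3-dihydropodocarpusflavone A | COc1ccc(-c2cc(=O)c3c(O)cc(O)c(-c4cc([C@@H]5CC(=O)c6c(O)cc(O)cc6O5)ccc4O)c3o2)cc1 | target

## Step count and risks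
Total step count: 3. Longest linear sequence: 3 (1 → 5 → 7 → 9).

**Most likely to fail: step 2.**
- Risks:
  - formation of the 3'–6'' isomer;
  - homo-coupling of 6;
  - C–O coupling;
  - oxidation of 6 at C2–H to apigenin;
  - limited solubility of 5 in HFIP.
- Fallback: give up the dehydrogenative coupling for a halide/boronate cross-coupling and build the flavanone unit afterwards. This sets out from 5 and comes back to the route at 8.
- 5 is protected (MOMCl, NaH, DMF) to give 5,7-bis(methoxymethoxy)-4'-methoxyflavone F2. NIS in DMF iodinates this at C8, the known site for 5,7-dialkoxyflavones, to give 8-iodo-5,7-bis(methoxymethoxy)-4'-methoxyflavone F3.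
- Commercial 3-bromo-4-hydroxybenzaldehyde is borylated (B2pin2, Pd(dppf)Cl2, KOAc, dioxane, 90 °C) to give 4-hydroxy-3-(4,4,5,5-tetramethyl-1,3,2-dioxaborolan-2-yl)benzaldehyde F4.
- Suzuki–Miyaura coupling of F3 with F4 (Pd(PPh3)4, K2CO3, dioxane–H2O, 90 °C) gives 8-(5-formyl-2-hydroxyphenyl)-5,7-bis(methoxymethoxy)-4'-methoxyflavone F5.
- Catalytic HCl in MeOH at 45 °C removes both acetals to give 8-(5-formyl-2-hydroxyphenyl)acacetin F6.
- Claisen–Schmidt condensation of F6 with 1 in 50% KOH/EtOH gives the alkaline solution of 8. This goes straight into the buffer quench and enzymatic closure of step 3.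

**Second: step 3.**
- Risks:
  - The isomerase may bind the bulky C3-substituted chalcone poorly, so that racemic background closure competes.
  - Incomplete opening leaves racemate. This can be reduced by repeating the open/close cycle, with chiral HPLC control.
- Fallback: set the stereocentre on the monomer, where the enzyme meets its native substrate, and couple afterwards. This sets out from 6 and comes back to the route at 9.
- 6 is opened with 50% KOH and quenched into KH2PO4 buffer to give naringenin chalcone F7. Chalcone isomerase closes this to (2S)-naringenin F8 in more than 99% ee.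
- F8 then takes the place of 6 in the anodic coupling with 5. The weakly acidic HFIP medium offers no base-mediated ring-opening pathway, so C2 should be retained and 9 is obtained directly.

**Third: step 1.**
- Risks:
  - The unprotected phloroacetophenone may undergo C-alkylation on ring A by the iminium ion.
  - The condensation may be low-yielding.
- Fallback: replace the aldehyde cascade by C-acylation and cyclodehydration. This sets out from 1 and comes back to the route at 5.
- The lithium polyanion of 1 (LiN(SiMe3)2, 5 equiv, THF, −78 → −10 °C) is acylated at the methyl carbon with 4-methoxybenzoyl chloride. This gives 1-(2,4,6-trihydroxyphenyl)-3-(4-methoxyphenyl)propane-1,3-dione F1.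
- H2SO4 in AcOH at 95 °C cyclodehydrates F1 to 5.

## Further compounds
F1 | step 1 | 1-(2,4,6-trihydroxyphenyl)-3-(4-methoxyphenyl)propane-1,3-dione | COc1ccc(C(=O)CC(=O)c2c(O)cc(O)cc2O)cc1
F2 | step 2 | 5,7-bis(methoxymethoxy)-4'-methoxyflavone | COc1ccc(-c2cc(=O)c3c(OCOC)cc(OCOC)cc3o2)cc1
F3 | step 2 | 8-iodo-5,7-bis(methoxymethoxy)-4'-methoxyflavone | COc1ccc(-c2cc(=O)c3c(OCOC)cc(OCOC)c(I)c3o2)cc1
F4 | step 2 | 4-hydroxy-3-(4,4,5,5-tetramethyl-1,3,2-dioxaborolan-2-yl)benzaldehyde | CC1(C)OB(c2cc(C=O)ccc2O)OC1(C)C
F5 | step 2 | 8-(5-formyl-2-hydroxyphenyl)-5,7-bis(methoxymethoxy)-4'-methoxyflavone | COc1ccc(-c2cc(=O)c3c(OCOC)cc(OCOC)c(-c4cc(C=O)ccc4O)c3o2)cc1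
F6 | step 2 | 8-(5-formyl-2-hydroxyphenyl)acacetin | COc1ccc(-c2cc(=O)c3c(O)cc(O)c(-c4cc(C=O)ccc4O)c3o2)cc1
F7 | step 3 | naringenin chalcone ((E)-2',4',6',4-tetrahydroxychalcone) | O=C(/C=C/c1ccc(O)cc1)c1c(O)cc(O)cc1O
F8 | step 3 | (2S)-naringenin | O=C1C[C@@H](c2ccc(O)cc2)Oc2cc(O)cc(O)c21
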